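You have two percentages and one direction to find, for two flasks that differ in their charge of Ve.

| flask | Dz | Ve | Ez | time |
|---|---|---|---|---|
| noon | 0.40 M | 0.600 M | 0.400 M | 30 min |
| winter | 0.40 M | 0.900 M | 0.400 M | 30 min |

    Dz + Ve → Wu + Lx (k1 = 0.41 M⁻¹ min⁻¹)
    Ve + Wu ⇌ Jy, settled at all times (K2 = 2400 M⁻¹)
    Dz + Ez → Xo (k3 = 0.047 M⁻¹ min⁻¹)
    Lx → Vy (k4 = 0.0033 min⁻¹)

- part of the Dz that has reacted at the end, noon
- part of the Dz that has reacted at the end, winter
- what raising the concentration of Ve from its lowest to its highest value here does to the part of the Dz that has reacted (changes below 5 percentage points count as none) (no change / it falls / it rises)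

The bench rule counts equivalents and half-lives. At noon Ve stands at 1.50 per Dz, and the half-life of Dz by the Ve route, 2.8 min, is short against the 30 min allowed, so the rule promises full conversion.

The rule charges one Ve per Dz, and that is where it stops working. The equilibrium constant of the balance times [Ve] at the start is 1400 at noon, so each Wu formed takes a second Ve into Jy. At two Ve per Dz, the noon charge pays for 75.0% of the Dz, and the winter charge for 112%. This share, [Ve] charged over two times [Dz] charged, is the cover. The bench rule holds down to a cover of one. Winter lies above that border, while noon lies below it, which makes Ve the limiting reagent at noon.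

In my reckoning the uncovered 25.0% at noon is left to the Ez route, whose half-life for Dz, with the concentrations as charged, is 37 min. With [Ez] held at its charge, that route takes 43.1% of the Dz it acts on during the run.

noon: 75.0% + 25.0% × 43.1% = 85.8%

winter, the cover capped at the whole charge: 100%

The gap is 14 percentage points, so my answer on the direction is it rises.

The forecast gave 87% at noon, 98% in winter and it rises, on the ground that “each Wu formed removes a second Ve”.

The simulation gives 86.7% at noon and 98.2% in winter, and the part reacted changes by 11 points: it rises.

At noon Lx and Vy together hold 71.2% of the charged Dz at the end, against the cover of 75.0%, and Xo holds 15.5%. A neighbour of noon charged with 0.15 M of Ve has a cover of 18.7%, and the same reckoning gives 53.7%. That flask reaches 50.6%, with 19.9% of the Dz in Lx and Vy and 49.4% still present as Dz at 30.0 min.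

The constants come from no measurement; the flask was simulated.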